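In a one-step world the substrate lost would appear as product, but 2.50 min into the dawn run the readings show substrate 74.9%, product 11.4% and intermediate 14.6%. So we sort what happens by speed.

in all of them: substrate 0.50 mM
- dawn: reagent 0.50 mM; precatalyst 50 µM; run made earlier
- grey: reagent 0.500 mM; precatalyst 100 µM; time 8.0 min
- green: reagent 0.500 mM; precatalyst 100 µM; time 10 min

dawn run (percent of the substrate charged)

| time / min | substrate / % | product / % | intermediate / % |
|---|---|---|---|
| 0.200 | 93.3 | 1.2 | 5.8 |
| 0.333 | 89.0 | 4.4 | 10.9 |
| 0.667 | 82.4 | 0 | 16.4 |
| 1.33 | 79.3 | 6.3 | 14.8 |
| 2.50 | 74.9 | 11.4 | 14.6 |

(each reading ± 1 percentage point)

- what was read earlier has a scatter of 1 percentage point, one standard deviation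
- no earlier run changes the charge of precatalyst; that part of a forecast is a guess

1. which of these there is most of at the end, counted by the substrate in it, grey (substrate / intermediate / product)
2. which of these there is most of at the end, counted by the substrate in it, green (substrate / intermediate / product)
3. amount of the one of these that there is most of at the end, in percent of the substrate charged, grey
4. amount of the one of these that there is most of at the end, in percent of the substrate charged, green

On the first rung of our ladder, the intermediate climbs to 16.4% by 0.667 min in the dawn run and then stops climbing. On the next rung, [intermediate]/[substrate] reads 0.199 at 0.667 min and 0.195 at 2.50 min, while the substrate keeps falling. We therefore read the two as a pre-equilibrium, a fixed split that follows the substrate down.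

Product formation is the last rung, and we take it to lead toward a flask of product. Let p be the fraction turned to product and q what remains. With equal charges, and assuming one reagent per product, reagent and the intermediate pool both scale with q. We assume the rate goes as their product times the catalyst, where e is charged [precatalyst]/charged [substrate]:

dp/dt = λ e q q, so p/q = λ e t

We call λ the odds rate per equivalent of catalyst. The last dawn reading, which carries the scatter, gives:

λ = 0.515 min⁻¹

Taking the catalyst as proportional to its charge, which is a guess, we reckon:

grey: p/q = 0.823, so p = 45.2%

green: p/q = 1.03, so p = 50.7%

By our reckoning the split then leaves substrate at 45.9% in grey, 0.73 percentage points above product and too close for us to call, and at 41.3% in green.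

The forecast names product at 65% in grey and product at 78% in green, above our figures, and says “Product should still dominate”.

The flasks give product at 50.1% in grey and product at 56.0% in green.

    precatalyst → catalyst (k = 0.0480 s⁻¹)
    reagent + catalyst + intermediate → catalyst + product (k = 2.60 × 10⁵ M⁻² s⁻¹)
    substrate + catalyst ⇌ catalyst + intermediate (K = 0.210, k = 540 M⁻¹ s⁻¹)

At 10.0 min in green the exchange between substrate and intermediate relaxes with a half-life of 2.23 s, far shorter than the half-life of 12 min that reagent has by the product step at that time, and [intermediate]/[substrate] stands at 0.206. Where the last dawn reading gave 0.515 min⁻¹, the product odds give λ = 0.628 min⁻¹ in grey and 0.636 min⁻¹ in green, and the neighbour of green with 0.060 mM of precatalyst, at 43.1% product, gives 0.631 min⁻¹.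

All runs come from a simulation from invented constants; the scatter is artificial.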